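**Plan**

1. Cuts (side chain numbered C1', the CH2 on the quinone, to C35'): the two C=O groups of ring A (the quinone ring) are taken back to OMe, then the chain is cut at C13'–C14', between the CH2 two carbons beyond the C11' methyl stereocentre and the H-bearing carbon of the C14'=C15' alkene.
2. Enabling feature: C13' is an unbranched CH2 that can be the end carbon of a vinyl group on C11' (9-BBN puts boron there), and C14'H=C15'(CH3) is the 2-methylalk-1-enyl pattern that syn-methylalumination/iodination of a terminal alkyne gives as the (E)-iodide. An sp3–sp2 Suzuki–Miyaura coupling therefore joins a C29 arene head to a C29 tail and fixes 14'E.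
3. Tail cuts: C28'–C29' (allyl–alkyl copper coupling of (R)-citronellyl Grignard reagent with ω-bromofarnesyl acetate), C16'–C17' (propargylation), C15'–CH3 (carboalumination).
4. Head cuts: C9'–C10' (alkyl–alkyl copper coupling of two chiral-pool bromides), C3'–C4' (acetylide), C3'–CH3 and C1'–C2' (carboalumination, nickel-catalysed benzylation), C12'=C13' (Wittig).
5. Stereochemistry: C31' from (R)-citronellyl bromide, C7' from (S)-citronellyl bromide, C11' from (R)-3-bromo-2-methylpropan-1-ol, none made or broken on the way; 18'E, 22'E, 26'E from (2E,6E)-farnesyl acetate; 2'E and 14'E from syn-carboalumination, kept in both couplings.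
6. Forward order: tail iodide (steps 1–7), benzylic chloride (8–9), head alkene (10–18), union (19), oxidative demethylation to the quinone (20); no ring is built, ring A only changes oxidation level.

Key step: step 19

Remark: (2E,6E)-farnesyl acetate, both citronellyl bromides, (R)-3-bromo-2-methylpropan-1-ol and menadione are taken as catalogue chemicals of high isomeric and enantiomeric purity.

**Route**

Step 1
Reactants: 1 (2E,6E)-farnesyl acetate
Product: 2 (2E,6E,10E)-12-hydroxy-3,7,11-trimethyldodeca-2,6,10-trien-1-yl acetate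
Conditions: SeO2 (0.1 equiv), t-BuOOH (3 equiv), salicylic acid (0.1 equiv), CH2Cl2, 0 °C to rt
Reagents that add atoms: selenium dioxide O=[Se]=O (catalytic carrier of the oxygen); tert-butyl hydroperoxide CC(C)(C)OO (stoichiometric source of the oxygen)
Why: Catalytic SeO2 allylic oxidation (ene reaction, then [2,3]-sigmatropic shift) should hydroxylate the (E)-methyl of the terminal trisubstituted alkene, because the C2=C3 alkene is deactivated by the allylic acetate and the gem-dimethyl end is the most accessible ene donor.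

Step 2
Reactants: 2 (ω-hydroxyfarnesyl acetate)
Product: 3 (2E,6E,10E)-12-bromo-3,7,11-trimethyldodeca-2,6,10-trien-1-yl acetate
Conditions: CBr4, PPh3, CH2Cl2, 0 °C
Reagents that add atoms: carbon tetrabromide BrC(Br)(Br)Br
Why: Appel bromination displaces the oxyphosphonium ion of a primary allylic alcohol by SN2 without allylic transposition and leaves the acetate and the (E)-alkenes alone.

Step 3
Reactants: 3 (ω-bromofarnesyl acetate); 4 (6R)-8-bromo-2,6-dimethyloct-2-ene [(R)-citronellyl bromide]
Product: 6 (2E,6E,10E,15S)-3,7,11,15,19-pentamethylicosa-2,6,10,18-tetraen-1-yl acetate, via (R)-citronellylmagnesium bromide 5 (not isolated)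
Conditions: 4, Mg turnings, THF, 40 °C; the solution of 5 added to 3, Li2CuCl4 (3 mol %), THF, −78 °C to −20 °C
Reagents that add atoms: none
Why: Kochi–Schlosser-type copper-catalysed coupling of a primary Grignard reagent with a primary allylic bromide should go by α (SN2) substitution with retention of 10E and much faster than addition to the acetate at low temperature, and the C15 stereocentre comes unchanged from 4 (the descriptor changes from R to S only because the priorities change).

Step 4
Reactants: 6 (C25 allylic acetate)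
Product: 7 (2E,6E,10E,15S)-3,7,11,15,19-pentamethylicosa-2,6,10,18-tetraen-1-ol
Conditions: K2CO3 (cat.), MeOH, rt
Reagents that add atoms: none
Why: Base-catalysed transesterification frees the allylic alcohol without touching alkenes or the stereocentre.

Step 5
Reactants: 7 (C25 allylic alcohol)
Product: 8 (2E,6E,10E,15S)-1-bromo-3,7,11,15,19-pentamethylicosa-2,6,10,18-tetraene
Conditions: PBr3 (0.4 equiv), Et2O, −10 °C
Reagents that add atoms: phosphorus tribromide BrP(Br)Br
Why: PBr3 converts primary polyprenyl alcohols into the (E)-allylic bromides by SN2 displacement of the bromophosphite at low temperature.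

Step 6
Reactants: 8 (C25 allylic bromide)
Product: 10 (5E,9E,13E,18S)-6,10,14,18,22-pentamethyltricosa-5,9,13,21-tetraen-1-yne, via C-silyl enyne 9 (not isolated)
Conditions: 1-(trimethylsilyl)propyne, n-BuLi, THF, −78 °C to −20 °C; then 8, −78 °C to 0 °C; then K2CO3 (cat.), MeOH, rt
Reagents that add atoms: 1-(trimethylsilyl)propyne CC#C[Si](C)(C)C
Why: 3-Lithio-1-(trimethylsilyl)propyne alkylates primary allylic halides at its propargylic carbon by SN2 attack (the silyl group suppresses allene formation), and mild methanolysis then cleaves the C–Si bond to give the terminal 1,5-enyne.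

Step 7
Reactants: 10 (tail enyne)
Product: 12 (1E,5E,9E,13E,18S)-1-iodo-2,6,10,14,18,22-hexamethyltricosa-1,5,9,13,21-pentaene, via alkenyldimethylalane 11 (not isolated)
Conditions: Me3Al (2.5 equiv), Cp2ZrCl2 (0.25 equiv), CH2Cl2, 0 °C to rt; then I2, THF, −30 °C to 0 °C
Reagents that add atoms: trimethylaluminium C[Al](C)C; iodine II
Why: Negishi zirconium-catalysed carboalumination adds CH3–Al syn across the terminal alkyne with methyl on the internal carbon, and iodinolysis of the C–Al bond with retention gives the (E)-2-methylalk-1-enyl iodide, the trisubstituted alkenes being inert to both reagents.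

Step 8
Reactants: 13 2-methylnaphthalene-1,4-dione (menadione)
Product: 15 1,4-dimethoxy-2-methylnaphthalene, via menadiol 14 (not isolated)
Conditions: Na2S2O4, Bu4NBr (cat.), THF/H2O, rt; then aq KOH, Me2SO4, rt
Reagents that add atoms: dimethyl sulfate COS(=O)(=O)OC
Why: Dithionite reduces the quinone to the hydroquinone, whose dianion is methylated twice (Williamson ether synthesis), which masks ring A against borane, base and palladium.

Step 9
Reactants: 15 (1,4-dimethoxy-2-methylnaphthalene)
Product: 16 2-(chloromethyl)-1,4-dimethoxy-3-methylnaphthalene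
Conditions: (CH2O)n, conc. aq HCl, AcOH, rt
Reagents that add atoms: formaldehyde (as paraformaldehyde) C=O; hydrogen chloride Cl
Why: Blanc chloromethylation attacks the only free position of the electron-rich dimethoxylated ring (C3, ortho to OMe) and gives the benzylic chloride.

Step 10
Reactants: 17 (2R)-3-bromo-2-methylpropan-1-ol
Product: 18 [(2R)-3-bromo-2-methylpropoxy](tert-butyl)dimethylsilane
Conditions: TBSCl, imidazole, CH2Cl2, 0 °C to rt
Reagents that add atoms: tert-butyldimethylsilyl chloride CC(C)(C)[Si](C)(C)Cl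
Why: Silylation masks the hydroxyl so that the bromide can be turned into a Grignard reagent; the stereocentre is not involved.

Step 11
Reactants: 18 (silyl ether of the bromo alcohol); 19 (6S)-8-bromo-2,6-dimethyloct-2-ene [(S)-citronellyl bromide]
Product: 21 tert-butyl(dimethyl){[(2S,6R)-2,6,10-trimethylundec-9-en-1-yl]oxy}silane, via silyloxypropyl Grignard reagent 20 (not isolated)
Conditions: 18, Mg turnings, THF, reflux; then 19, Li2CuCl4 (3 mol %), THF, −10 °C to rt
Reagents that add atoms: none
Why: Kochi–Schlosser copper-catalysed sp3–sp3 coupling of the primary Grignard reagent with the unbranched primary bromide forms C9'–C10', and both stereocentres (C11' from 17, C7' from 19) lie away from the reacting carbons and pass through unchanged.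

Step 12
Reactants: 21 (C15 silyl ether with prenyl end)
Product: 23 (4R,8S)-9-{[tert-butyl(dimethyl)silyl]oxy}-4,8-dimethylnonan-1-ol, via aldehyde 22 (not isolated)
Conditions: O3, CH2Cl2/MeOH, −78 °C; then NaBH4, −78 °C to rt
Reagents that add atoms: ozone [O-][O+]=O
Why: Ozonolysis cleaves the only alkene and borohydride reduces the peroxidic intermediates and the aldehyde in the same flask to the primary alcohol, the silyl ether and stereocentres being unaffected.

Step 13
Reactants: 23 (primary alcohol)
Product: 24 tert-butyl{[(2S,6R)-9-iodo-2,6-dimethylnonyl]oxy}dimethylsilane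
Conditions: I2, PPh3, imidazole, CH2Cl2, 0 °C to rt
Reagents that add atoms: iodine II
Why: Appel-type iodination converts the primary alcohol into the iodide by SN2 displacement of the oxyphosphonium ion.

Step 14
Reactants: 24 (primary iodide)
Product: 25 tert-butyl{[(2S,6R)-2,6-dimethylundec-10-yn-1-yl]oxy}dimethylsilane
Conditions: LiC≡CH·H2NCH2CH2NH2, DMSO, rt
Reagents that add atoms: lithium acetylide–ethylenediamine complex [Li]C#C.NCCN
Why: SN2 alkylation of lithium acetylide by the unhindered primary iodide in DMSO installs the terminal alkyne C3'≡C2'.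

Step 15
Reactants: 25 (head alkyne); 16 (benzylic chloride)
Product: 27 tert-butyl{[(2S,6R,10E)-12-(1,4-dimethoxy-3-methylnaphthalen-2-yl)-2,6,10-trimethyldodec-10-en-1-yl]oxy}dimethylsilane, via alkenyldimethylalane 26 (not isolated)
Conditions: Me3Al (2.5 equiv), Cp2ZrCl2 (0.25 equiv), ClCH2CH2Cl, rt; volatiles removed; then 16, NiCl2(PPh3)2 (5 mol %) reduced with n-BuLi (10 mol %) to zerovalent nickel, THF, 0 °C to rt
Reagents that add atoms: trimethylaluminium C[Al](C)C
Why: Negishi syn-methylalumination sets the (E)-trisubstituted C2'=C3' alkene with methyl on C3', and nickel-catalysed cross-coupling of the alkenylalane with the benzylic chloride forms C1'–C2' with retention of geometry, the remote silyl ether being tolerated.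

Step 16
Reactants: 27 (silyl ether)
Product: 28 (2S,6R,10E)-12-(1,4-dimethoxy-3-methylnaphthalen-2-yl)-2,6,10-trimethyldodec-10-en-1-ol
Conditions: Bu4NF, THF, 0 °C to rt
Reagents that add atoms: none
Why: Fluoride cleaves the Si–O bond and releases the primary alcohol without affecting the aryl methyl ethers or the alkene.

Step 17
Reactants: 28 (primary alcohol)
Product: 29 (2S,6R,10E)-12-(1,4-dimethoxy-3-methylnaphthalen-2-yl)-2,6,10-trimethyldodec-10-enal
Conditions: Dess–Martin periodinane, CH2Cl2, 0 °C to rt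
Reagents that add atoms: none
Why: Dess–Martin oxidation gives the α-methyl aldehyde under non-enolising conditions, so the adjacent stereocentre (C11') should keep its configuration.

Step 18
Reactants: 29 (α-methyl aldehyde)
Product: 30 1,4-dimethoxy-2-methyl-3-[(2E,7R,11S)-3,7,11-trimethyltrideca-2,12-dien-1-yl]naphthalene
Conditions: Ph3PCH3Br, KN(SiMe3)2, THF, 0 °C; then 29, −78 °C to 0 °C
Reagents that add atoms: methyltriphenylphosphonium bromide C[P+](c1ccccc1)(c1ccccc1)c1ccccc1.[Br-]
Why: Wittig methylenation with the non-stabilised ylide at low temperature should convert the aldehyde into the vinyl group faster than it enolises, so the now allylic stereocentre C11' is retained.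

Step 19
Reactants: 30 (head alkene); 12 (tail (E)-vinyl iodide)
Product: 32 1,4-dimethoxy-2-methyl-3-[(2E,7R,11S,14E,18E,22E,26E,31S)-3,7,11,15,19,23,27,31,35-nonamethylhexatriaconta-2,14,18,22,26,34-hexaen-1-yl]naphthalene, via B-alkyl-9-BBN 31 (not isolated)
Conditions: 9-BBN (1.2 equiv), THF, 0 °C to rt; then aq Cs2CO3; then 12, PdCl2(dppf) (5 mol %), AsPh3 (5 mol %), DMF/THF/H2O, rt
Reagents that add atoms: none
Why: 9-BBN adds syn across the monosubstituted C12'=C13' alkene of 30 with boron on the terminal carbon and ignores the trisubstituted C2'=C3' alkene, and aqueous Cs2CO3 then destroys residual B–H and forms the hydroxyborate before 12 is added, so the five trisubstituted alkenes of 12 never meet a borane. Zerovalent palladium formed from PdCl2(dppf) inserts into the C14'–I bond with retention, the primary alkyl group passes from boron to palladium, and reductive elimination forms the C13'–C14' bond. The closest known reaction type is the B-alkyl Suzuki–Miyaura coupling of alkyl-9-BBN reagents with (E)-2-methylalk-1-enyl iodides. No ring is closed and no stereocentre is created: C7', C11' and C31' are spectators and 14'E is that of the iodide. The step needs chemoselective oxidative addition at C–I and suppression of β-hydride elimination in the alkylpalladium, which the wide-bite-angle dppf ligand and the unhindered primary alkylborane should secure. The 1,4-dimethoxynaphthalene oxidation level is what lets ring A survive the borane, the base and the palladium catalyst.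

Step 20
Reactants: 32 (coupled dimethyl ether)
Product: 33 2-methyl-3-[(2E,7R,11S,14E,18E,22E,26E,31S)-3,7,11,15,19,23,27,31,35-nonamethylhexatriaconta-2,14,18,22,26,34-hexaen-1-yl]naphthalene-1,4-dione
Conditions: (NH4)2Ce(NO3)6 (2.5 equiv), MeCN/CH2Cl2/H2O, 0 °C
Reagents that add atoms: water O (supplies both quinone oxygens; the methoxy groups leave as methanol)
Why: Oxidative demethylation by tetravalent cerium (two one-electron oxidations of the electron-rich arene, attack of water at C1 and C4, loss of two methanol) should give the 1,4-quinone and leave the isolated alkenes and the stereocentres untouched.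

**Compound list**

1 | (2E,6E)-3,7,11-trimethyldodeca-2,6,10-trien-1-yl acetate [(2E,6E)-farnesyl acetate] | CC(C)=CCC/C(C)=C/CC/C(C)=C/COC(C)=O | starting material
2 | (2E,6E,10E)-12-hydroxy-3,7,11-trimethyldodeca-2,6,10-trien-1-yl acetate | OC/C(C)=C/CC/C(C)=C/CC/C(C)=C/COC(C)=O | intermediate
3 | (2E,6E,10E)-12-bromo-3,7,11-trimethyldodeca-2,6,10-trien-1-yl acetate | BrC/C(C)=C/CC/C(C)=C/CC/C(C)=C/COC(C)=O | intermediate
4 | (6R)-8-bromo-2,6-dimethyloct-2-ene [(R)-citronellyl bromide] | CC(C)=CCC[C@@H](C)CCBr | starting material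
5 | [(3R)-3,7-dimethyloct-6-en-1-yl]magnesium bromide | CC(C)=CCC[C@@H](C)CC[Mg]Br | intermediate (not isolated)
6 | (2E,6E,10E,15S)-3,7,11,15,19-pentamethylicosa-2,6,10,18-tetraen-1-yl acetate | CC(C)=CCC[C@@H](C)CCC/C(C)=C/CC/C(C)=C/CC/C(C)=C/COC(C)=O | intermediate
7 | (2E,6E,10E,15S)-3,7,11,15,19-pentamethylicosa-2,6,10,18-tetraen-1-ol | CC(C)=CCC[C@@H](C)CCC/C(C)=C/CC/C(C)=C/CC/C(C)=C/CO | intermediate
8 | (2E,6E,10E,15S)-1-bromo-3,7,11,15,19-pentamethylicosa-2,6,10,18-tetraene | CC(C)=CCC[C@@H](C)CCC/C(C)=C/CC/C(C)=C/CC/C(C)=C/CBr | intermediate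
9 | trimethyl[(5E,9E,13E,18S)-6,10,14,18,22-pentamethyltricosa-5,9,13,21-tetraen-1-yn-1-yl]silane | CC(C)=CCC[C@@H](C)CCC/C(C)=C/CC/C(C)=C/CC/C(C)=C/CCC#C[Si](C)(C)C | intermediate (not isolated)
10 | (5E,9E,13E,18S)-6,10,14,18,22-pentamethyltricosa-5,9,13,21-tetraen-1-yne | CC(C)=CCC[C@@H](C)CCC/C(C)=C/CC/C(C)=C/CC/C(C)=C/CCC#C | intermediate
11 | dimethyl[(1E,5E,9E,13E,18S)-2,6,10,14,18,22-hexamethyltricosa-1,5,9,13,21-pentaen-1-yl]alumane | CC(C)=CCC[C@@H](C)CCC/C(C)=C/CC/C(C)=C/CC/C(C)=C/CC/C(C)=C/[Al](C)C | intermediate (not isolated)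
12 | (1E,5E,9E,13E,18S)-1-iodo-2,6,10,14,18,22-hexamethyltricosa-1,5,9,13,21-pentaene | CC(C)=CCC[C@@H](C)CCC/C(C)=C/CC/C(C)=C/CC/C(C)=C/CC/C(C)=C/I | intermediate
13 | 2-methylnaphthalene-1,4-dione (menadione) | CC1=CC(=O)c2ccccc2C1=O | starting material
14 | 2-methylnaphthalene-1,4-diol (menadiol) | Cc1cc(O)c2ccccc2c1O | intermediate (not isolated)
15 | 1,4-dimethoxy-2-methylnaphthalene | COc1cc(C)c(OC)c2ccccc12 | intermediate
16 | 2-(chloromethyl)-1,4-dimethoxy-3-methylnaphthalene | COc1c(CCl)c(C)c(OC)c2ccccc12 | intermediate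
17 | (2R)-3-bromo-2-methylpropan-1-ol | OC[C@@H](C)CBr | starting material
18 | [(2R)-3-bromo-2-methylpropoxy](tert-butyl)dimethylsilane | CC(C)(C)[Si](C)(C)OC[C@@H](C)CBr | intermediate
19 | (6S)-8-bromo-2,6-dimethyloct-2-ene [(S)-citronellyl bromide] | CC(C)=CCC[C@H](C)CCBr | starting material
20 | [(2R)-3-{[tert-butyl(dimethyl)silyl]oxy}-2-methylpropyl]magnesium bromide | CC(C)(C)[Si](C)(C)OC[C@@H](C)C[Mg]Br | intermediate (not isolated)
21 | tert-butyl(dimethyl){[(2S,6R)-2,6,10-trimethylundec-9-en-1-yl]oxy}silane | CC(C)(C)[Si](C)(C)OC[C@@H](C)CCC[C@@H](C)CCC=C(C)C | intermediate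
22 | (4R,8S)-9-{[tert-butyl(dimethyl)silyl]oxy}-4,8-dimethylnonanal | CC(C)(C)[Si](C)(C)OC[C@@H](C)CCC[C@@H](C)CCC=O | intermediate (not isolated)
23 | (4R,8S)-9-{[tert-butyl(dimethyl)silyl]oxy}-4,8-dimethylnonan-1-ol | CC(C)(C)[Si](C)(C)OC[C@@H](C)CCC[C@@H](C)CCCO | intermediate
24 | tert-butyl{[(2S,6R)-9-iodo-2,6-dimethylnonyl]oxy}dimethylsilane | CC(C)(C)[Si](C)(C)OC[C@@H](C)CCC[C@@H](C)CCCI | intermediate
25 | tert-butyl{[(2S,6R)-2,6-dimethylundec-10-yn-1-yl]oxy}dimethylsilane | CC(C)(C)[Si](C)(C)OC[C@@H](C)CCC[C@@H](C)CCCC#C | intermediate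
26 | [(1E,6R,10S)-11-{[tert-butyl(dimethyl)silyl]oxy}-2,6,10-trimethylundec-1-en-1-yl]dimethylalumane | CC(C)(C)[Si](C)(C)OC[C@@H](C)CCC[C@@H](C)CCC/C(C)=C/[Al](C)C | intermediate (not isolated)
27 | tert-butyl{[(2S,6R,10E)-12-(1,4-dimethoxy-3-methylnaphthalen-2-yl)-2,6,10-trimethyldodec-10-en-1-yl]oxy}dimethylsilane | CC(C)(C)[Si](C)(C)OC[C@@H](C)CCC[C@@H](C)CCC/C(C)=C/Cc1c(C)c(OC)c2ccccc2c1OC | intermediate
28 | (2S,6R,10E)-12-(1,4-dimethoxy-3-methylnaphthalen-2-yl)-2,6,10-trimethyldodec-10-en-1-ol | OC[C@@H](C)CCC[C@@H](C)CCC/C(C)=C/Cc1c(C)c(OC)c2ccccc2c1OC | intermediate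
29 | (2S,6R,10E)-12-(1,4-dimethoxy-3-methylnaphthalen-2-yl)-2,6,10-trimethyldodec-10-enal | O=C[C@@H](C)CCC[C@@H](C)CCC/C(C)=C/Cc1c(C)c(OC)c2ccccc2c1OC | intermediate
30 | 1,4-dimethoxy-2-methyl-3-[(2E,7R,11S)-3,7,11-trimethyltrideca-2,12-dien-1-yl]naphthalene | C=C[C@@H](C)CCC[C@@H](C)CCC/C(C)=C/Cc1c(C)c(OC)c2ccccc2c1OC | intermediate
31 | 9-[(3R,7R,11E)-13-(1,4-dimethoxy-3-methylnaphthalen-2-yl)-3,7,11-trimethyltridec-11-en-1-yl]-9-borabicyclo[3.3.1]nonane (C3 is the former 11S centre; only the priorities change) | B1(C2CCCC1CCC2)CC[C@@H](C)CCC[C@@H](C)CCC/C(C)=C/Cc3c(C)c(OC)c4ccccc4c3OC | intermediate (not isolated)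
32 | 1,4-dimethoxy-2-methyl-3-[(2E,7R,11S,14E,18E,22E,26E,31S)-3,7,11,15,19,23,27,31,35-nonamethylhexatriaconta-2,14,18,22,26,34-hexaen-1-yl]naphthalene | CC(C)=CCC[C@@H](C)CCC/C(C)=C/CC/C(C)=C/CC/C(C)=C/CC/C(C)=C/CC[C@@H](C)CCC[C@@H](C)CCC/C(C)=C/Cc1c(C)c(OC)c2ccccc2c1OC | intermediate
33 | 2-methyl-3-[(2E,7R,11S,14E,18E,22E,26E,31S)-3,7,11,15,19,23,27,31,35-nonamethylhexatriaconta-2,14,18,22,26,34-hexaen-1-yl]naphthalene-1,4-dione | CC(C)=CCC[C@@H](C)CCC/C(C)=C/CC/C(C)=C/CC/C(C)=C/CC/C(C)=C/CC[C@@H](C)CCC[C@@H](C)CCC/C(C)=C/CC1=C(C)C(=O)c2ccccc2C1=O | target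

**Step count**

Total: 20 steps. Longest linear sequence: 11 steps (17 to 33, steps 10–20).

**Steps most likely to fail**

1. Step 19. What may go wrong: slow transfer of the alkyl group from boron to palladium, protodeboronation of the borate, or β-hydride elimination in the alkylpalladium species. Fallback from 30 back to 32 by a Negishi coupling: 30 would be hydroborated with 9-BBN (borane 31) and oxidised with H2O2/NaOH to (3S,7R,11E)-13-(1,4-dimethoxy-3-methylnaphthalen-2-yl)-3,7,11-trimethyltridec-11-en-1-ol F1. I2, PPh3 and imidazole would turn this into 2-[(2E,7R,11S)-13-iodo-3,7,11-trimethyltridec-2-en-1-yl]-1,4-dimethoxy-3-methylnaphthalene F2. Zinc dust with LiCl in THF would insert into the C–I bond to give [(3S,7R,11E)-13-(1,4-dimethoxy-3-methylnaphthalen-2-yl)-3,7,11-trimethyltridec-11-en-1-yl]zinc iodide F3, and coupling of this with 12 under Pd(PPh3)4 catalysis in THF would give 32.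

2. Step 3. What may go wrong: attack of the Grignard reagent on the acetate carbonyl, γ (SN2') substitution, or loss of the 10E geometry through an allylcopper species. Fallback from 4 and 3 back to 7 by sulfone alkylation (Julia-type carbanion, no copper): 4 with PhSO2Na in DMF would give {[(3R)-3,7-dimethyloct-6-en-1-yl]sulfonyl}benzene F4. n-BuLi in THF at −78 °C would give [(3R)-3,7-dimethyl-1-(phenylsulfonyl)oct-6-en-1-yl]lithium F5. Alkylation of this soft carbanion with 3 by direct SN2 would give (2E,6E,10E,15R)-3,7,11,15,19-pentamethyl-13-(phenylsulfonyl)icosa-2,6,10,18-tetraen-1-yl acetate F6 as a mixture of C13 epimers (C15 is spatially unchanged). Mg in MeOH would then remove the sulfonyl group and methanolyse the acetate to give 7.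

3. Step 15. What may go wrong: reductive homocoupling of the benzylic chloride on nickel, protodemetalation of the alkenylalane, or erosion of the alkene geometry during transfer to nickel. Fallback from 25 and 16 back to 27 with the polarity of the C1'–C2' bond reversed: 25 would be carboaluminated as before and the alane 26 quenched with I2 to give tert-butyl{[(2S,6R,10E)-11-iodo-2,6,10-trimethylundec-10-en-1-yl]oxy}dimethylsilane F7, which can be purified. 16 with zinc dust and LiCl in THF would give [(1,4-dimethoxy-3-methylnaphthalen-2-yl)methyl]zinc chloride F8, and Negishi coupling of the two under Pd(PPh3)4 catalysis would give 27.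

**Further compounds**

F1 | step 19 | (3S,7R,11E)-13-(1,4-dimethoxy-3-methylnaphthalen-2-yl)-3,7,11-trimethyltridec-11-en-1-ol | OCC[C@@H](C)CCC[C@@H](C)CCC/C(C)=C/Cc1c(C)c(OC)c2ccccc2c1OC
F2 | step 19 | 2-[(2E,7R,11S)-13-iodo-3,7,11-trimethyltridec-2-en-1-yl]-1,4-dimethoxy-3-methylnaphthalene | ICC[C@@H](C)CCC[C@@H](C)CCC/C(C)=C/Cc1c(C)c(OC)c2ccccc2c1OC
F3 | step 19 | [(3S,7R,11E)-13-(1,4-dimethoxy-3-methylnaphthalen-2-yl)-3,7,11-trimethyltridec-11-en-1-yl]zinc iodide | I[Zn]CC[C@@H](C)CCC[C@@H](C)CCC/C(C)=C/Cc1c(C)c(OC)c2ccccc2c1OC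
F4 | step 3 | {[(3R)-3,7-dimethyloct-6-en-1-yl]sulfonyl}benzene | CC(C)=CCC[C@@H](C)CCS(=O)(=O)c1ccccc1
F5 | step 3 | [(3R)-3,7-dimethyl-1-(phenylsulfonyl)oct-6-en-1-yl]lithium | CC(C)=CCC[C@@H](C)CC([Li])S(=O)(=O)c1ccccc1
F6 | step 3 | (2E,6E,10E,15R)-3,7,11,15,19-pentamethyl-13-(phenylsulfonyl)icosa-2,6,10,18-tetraen-1-yl acetate (C13 epimers) | CC(C)=CCC[C@@H](C)CC(S(=O)(=O)c1ccccc1)C/C(C)=C/CC/C(C)=C/CC/C(C)=C/COC(C)=O
F7 | step 15 | tert-butyl{[(2S,6R,10E)-11-iodo-2,6,10-trimethylundec-10-en-1-yl]oxy}dimethylsilane | CC(C)(C)[Si](C)(C)OC[C@@H](C)CCC[C@@H](C)CCC/C(C)=C/I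
F8 | step 15 | [(1,4-dimethoxy-3-methylnaphthalen-2-yl)methyl]zinc chloride | COc1c(C[Zn]Cl)c(C)c(OC)c2ccccc12
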